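The rate constants are made up, and the outcome is calculated.

A small charge of solid L, 0.900 equiv against the G, has to dissolve before it can link with G, and the flask is reckoned here in fractions of the G charge.

    G + D → Z + Q (k1 = 0.69 M⁻¹ s⁻¹)
    L ⇌ D, rate k2*(cs2 - [D]) while solid is left; crystals form when [D] > cs2 (cs2 = 26 mM, k2 = 1.1 × 10⁻⁴ s⁻¹)

G 28 mM (fed, over 10 min); L 0.900 equiv; time 50 min

- as a solid, counted per litre of solution: L
- at the start none of L is in solution
- the reaction counts as stopped when no species that holds the G changes by six tenths of a point or more over the second half of the time
- run time (flask): 50 min

- at 50 min, what has stopped the reaction, if anything has (for what has run out or reacted, a solid counts together with what of it has only dissolved) (it is still moving / D has run out first / all of G has reacted / forward and back rates have come level)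
- how much of the G has reacted by 50 min
- how much Z there is at 50 min, in percent of the G charged
- amount of Z if the flask were left three thousand times as long, in percent of the G charged

Two ways of reckoning set the scale. The first takes the even case as its zero: the solid is no obstacle, the whole L stands dissolved at once as D, 25.2 mM, below the solubility 26 mM, and G meets it freely. The link then forms with a time constant of 0.959 min, well inside 50 min.

The second way follows the supply. D enters by dissolving, and that rate is highest, 0.172 mM min⁻¹, while D is near zero. This gives the solid clock, the time in which dissolving at its full rate hands over one whole G charge: 163 min. The fraction turned into Z then grows as time over this clock.

The two ways part by a factor of 170, and the first one cheats. With the whole charge of G present, D lives 0.863 min, while dissolving has a time constant of 152 min, so D is consumed far sooner than it gathers. On this reckoning free D rests near 0.529% of the charge, and dissolving is the rate-limiting step, its clock being far the longer.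

The rate of dissolving holds no G in its law, so it runs through the 10 min feed as well. Taking off the free D, this reckoning gives conv 30.1% and y_L 30.1%, one number, since each link takes one G.

At that full rate the solid needs 147 min to go, longer than the run, so the verdict is it is still moving. L is the limiting reagent, charged below G, so Z ends at 90.0%.

The forecast, lower than this reckoning, gives it is still moving, conv and y_L of 29.7%, and ever 90%, holding that "Z forms at essentially the dissolution rate".

The simulation gives it is still moving, conv 29.7%, y_L 29.7% and ever 90.0%.

The clock's figure stands 0.45 percentage points above the reading for this flask, where L still holds 66.2% of its own charge at 50.0 min. A neighbouring flask holds 110 mM of G with the equivalents kept. Its solid has the same top rate of dissolving, but its G charge is larger, so its clock is 641 min, and 50 min on that clock gives 7.80%. That neighbouring flask reads Z at 7.75% at 50.0 min, with G at 92.3%.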